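**Plan**

- Retrosynthesis: the eight benzyl ethers and three esters are removed last. The upper ring C is then cut at C2–C3 and C4–C4a in one operation. This gives an O-aryl oxocarbenium ion (upper rings A and B) and the complete lower flavan-3,4-diol carrying a Z-2-(benzoyloxy)vinyl group at C6.
- Enabling feature: in the upper unit O1 sits on ring A next to a free carbon (C4a) that is para to the C7 oxygen, and C2 is benzylic to ring B. C3 carries oxygen and C4 carries C6 of the lower ring A, which has oxygen ortho (C7) and para (O1) to that carbon. This is the adduct pattern of a cationic 2-oxadiene C4a=C8a–O1=C2 with a β-oxygenated, cation-stabilising styrene.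
- Lower unit: enol ester from terminal alkyne from C6 bromide. Its ring C is cut at O1–C2 (phenol opening of a cis-epoxide) and at C3–C4 (alkynylation of a salicylaldehyde).
- Forward order: ring A aldehyde and ring B alkyne, propargylic alcohol (C3–C4), Z alkene, epoxide, lower ring C (O1–C2), C6 alkyne, Z enol benzoate, union that closes the upper ring C, ester cleavage, hydrogenolysis.
- Stereochemistry: lower C4 from catalytic asymmetric alkynylation, lower C3 from hydroxyl-directed epoxidation of the Z allylic alcohol, lower C2 from inversion in the epoxide opening. Upper C2, C3 and C4 are all set in the key step: all-cis from Z geometry and endo approach, absolute sense from a chiral Brønsted acid.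

Key step: step 14

Assumption: the sense of induction of the chiral catalyst of step 7 follows the usual models; if the opposite configuration is delivered, the enantiomeric catalyst is used and nothing else changes. In step 14 the catalyst enantiomer that furnishes 22 is the one used.

Remark on descriptors: benzylation of the lower C7 oxygen and acetylation of the lower C4 oxygen change CIP rankings. The upper C4 is therefore S in 22 and 23 (R in 24) and the lower C3 is S in 20–22 (R elsewhere), although no centre changes its spatial arrangement.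

**Route**

Step 1
Reactants: 1 2,3-bis(benzyloxy)benzaldehyde
Product: 3 2,3-bis(benzyloxy)phenol, via aryl formate 2 (not isolated)
Conditions: mCPBA, CH2Cl2, 0 °C → rt; then K2CO3 (cat.), MeOH, rt
Reagents that add atoms: mCPBA, O=C(OO)c1cccc(Cl)c1
Why: Baeyer–Villiger (Dakin-type) oxidation, in which the electron-rich aryl group migrates to give the aryl formate that is methanolysed in the same flask to the phenol.

Step 2
Reactants: 4 3,4-bis(benzyloxy)benzaldehyde; 3 2,3-bis(benzyloxy)phenol
Product: 6 [2,3-bis(benzyloxy)phenoxy][3,4-bis(benzyloxy)phenyl]methyl pivalate, via chloro ester 5 (not isolated)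
Conditions: pivaloyl chloride, ZnCl2 (2 mol%), CH2Cl2, 0 °C → rt; then 3, i-Pr2NEt, −20 °C → rt
Reagents that add atoms: pivaloyl chloride, CC(C)(C)C(Cl)=O
Why: ZnCl2-catalysed addition of the acyl chloride across the aldehyde C=O gives the α-chloroalkyl ester, whose chloride is displaced by the phenol (acyloxyalkylation of a phenol) to give a mixed O-aryl O-acyl acetal that can later ionise only by loss of pivalate; the acetal carbon is racemic and becomes planar in step 14.

Step 3
Reactants: 7 2,3,4-trihydroxybenzaldehyde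
Product: 8 3,4-bis(benzyloxy)-2-hydroxybenzaldehyde
Conditions: BnBr (2.05 equiv), K2CO3 (2.1 equiv), DMF, rt
Reagents that add atoms: benzyl bromide, BrCc1ccccc1
Why: Williamson etherification that spares the C2 hydroxyl, which is hydrogen-bonded to the formyl group and is the least nucleophilic of the three.

Step 4
Reactants: 8 3,4-bis(benzyloxy)-2-hydroxybenzaldehyde
Product: 9 3,4-bis(benzyloxy)-5-bromo-2-hydroxybenzaldehyde
Conditions: NBS, MeCN, 0 °C
Reagents that add atoms: N-bromosuccinimide, O=C1CCC(=O)N1Br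
Why: electrophilic aromatic bromination goes para to the free hydroxyl and ortho to the C4 benzyloxy group, which places the halogen on the carbon that becomes C6 of the lower ring A.

Step 5
Reactants: 9 3,4-bis(benzyloxy)-5-bromo-2-hydroxybenzaldehyde
Product: 10 3,4-bis(benzyloxy)-5-bromo-2-(tert-butyldimethylsilyloxy)benzaldehyde
Conditions: TBSCl, imidazole, DMAP (cat.), DMF, rt
Reagents that add atoms: tert-butyldimethylsilyl chloride, CC(C)(C)[Si](C)(C)Cl
Why: silyl ether formation masks the future O1 through the organozinc, hydrogenation and peracid steps and is removable later with buffered fluoride.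

Step 6
Reactants: 4 3,4-bis(benzyloxy)benzaldehyde
Product: 11 1,2-bis(benzyloxy)-4-ethynylbenzene
Conditions: dimethyl (1-diazo-2-oxopropyl)phosphonate, K2CO3, MeOH, rt
Reagents that add atoms: dimethyl (1-diazo-2-oxopropyl)phosphonate (Ohira–Bestmann reagent), COP(=O)(OC)C(=[N+]=[N-])C(C)=O
Why: Seyferth–Gilbert homologation in the Ohira–Bestmann version converts the aldehyde into the terminal alkyne under mild carbonate conditions that leave the benzyl ethers untouched.

Step 7
Reactants: 10 3,4-bis(benzyloxy)-5-bromo-2-(tert-butyldimethylsilyloxy)benzaldehyde; 11 1,2-bis(benzyloxy)-4-ethynylbenzene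
Product: 13 (1R)-1-[3,4-bis(benzyloxy)-5-bromo-2-(tert-butyldimethylsilyloxy)phenyl]-3-[3,4-bis(benzyloxy)phenyl]prop-2-yn-1-ol, via zinc acetylide 12 (not isolated)
Conditions: Me2Zn, (R,R)-ProPhenol (10 mol%), Ph3P=O (20 mol%), toluene, 0 °C → rt; aq. NH4Cl
Reagents that add atoms: none
Why: zinc–ProPhenol-catalysed enantioselective alkynylation of the aldehyde (Trost) forms the C3–C4 bond and sets the carbinol centre (future lower C4) by catalyst-controlled attack on one aldehyde face.

Step 8
Reactants: 13 (1R)-1-[3,4-bis(benzyloxy)-5-bromo-2-(tert-butyldimethylsilyloxy)phenyl]-3-[3,4-bis(benzyloxy)phenyl]prop-2-yn-1-ol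
Product: 14 (1R,2Z)-1-[3,4-bis(benzyloxy)-5-bromo-2-(tert-butyldimethylsilyloxy)phenyl]-3-[3,4-bis(benzyloxy)phenyl]prop-2-en-1-ol
Conditions: H2 (1 atm), Pd/CaCO3 poisoned with Pb(OAc)2 (Lindlar catalyst), quinoline, EtOAc, rt
Reagents that add atoms: none
Why: Lindlar semihydrogenation adds hydrogen syn to the alkyne and should stop at the Z alkene, the aryl bromide and benzyl ethers being inert to the poisoned catalyst.

Step 9
Reactants: 14 (1R,2Z)-1-[3,4-bis(benzyloxy)-5-bromo-2-(tert-butyldimethylsilyloxy)phenyl]-3-[3,4-bis(benzyloxy)phenyl]prop-2-en-1-ol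
Product: 15 (S)-[3,4-bis(benzyloxy)-5-bromo-2-(tert-butyldimethylsilyloxy)phenyl]{(2R,3S)-3-[3,4-bis(benzyloxy)phenyl]oxiran-2-yl}methanol
Conditions: mCPBA, CH2Cl2/aq. NaHCO3 (two-phase), 0 °C
Reagents that add atoms: mCPBA, O=C(OO)c1cccc(Cl)c1
Why: hydroxyl-directed Prilezhaev epoxidation (Henbest effect), in which A(1,3) strain holds the carbinol hydrogen in the plane of the Z alkene so that the hydrogen-bonded peracid delivers oxygen to the face bearing the hydroxyl and gives the threo cis-epoxy alcohol (future C3, and C2 before its inversion).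

Step 10
Reactants: 15 (S)-[3,4-bis(benzyloxy)-5-bromo-2-(tert-butyldimethylsilyloxy)phenyl]{(2R,3S)-3-[3,4-bis(benzyloxy)phenyl]oxiran-2-yl}methanol
Product: 17 (2R,3R,4S)-7,8-bis(benzyloxy)-2-[3,4-bis(benzyloxy)phenyl]-6-bromochromane-3,4-diol, via free phenol 16 (not isolated)
Conditions: TBAF, AcOH, THF, 0 °C; then PPTS (cat.), CH2Cl2, 0 °C
Reagents that add atoms: none
Why: fluoride cleaves the aryl silyl ether and the freed phenol opens the cis-epoxide at its benzylic carbon in an acid-catalysed 6-endo intramolecular epoxide opening (flavan-3-ol ring closure) with inversion at C2 and retention at C3 and C4, which turns cis-epoxide plus threo carbinol into the 2,3-cis-3,4-trans diol.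

Step 11
Reactants: 17 (2R,3R,4S)-7,8-bis(benzyloxy)-2-[3,4-bis(benzyloxy)phenyl]-6-bromochromane-3,4-diol
Product: 19 (2R,3R,4S)-7,8-bis(benzyloxy)-2-[3,4-bis(benzyloxy)phenyl]-6-ethynylchromane-3,4-diol, via silyl alkyne 18 (not isolated)
Conditions: ethynyltrimethylsilane, PdCl2(MeCN)2 (3 mol%), XPhos (9 mol%), Cs2CO3, MeCN, 70 °C; then K2CO3 (cat.), MeOH, rt
Reagents that add atoms: ethynyltrimethylsilane, C#C[Si](C)(C)C
Why: copper-free Sonogashira coupling at the electron-rich C6 bromide followed by methanolytic removal of the alkynyl silyl group gives the terminal alkyne without touching the stereocentres.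

Step 12
Reactants: 19 (2R,3R,4S)-7,8-bis(benzyloxy)-2-[3,4-bis(benzyloxy)phenyl]-6-ethynylchromane-3,4-diol
Product: 20 (2R,3S,4S)-7,8-bis(benzyloxy)-2-[3,4-bis(benzyloxy)phenyl]-6-ethynylchromane-3,4-diyl diacetate
Conditions: Ac2O, pyridine, DMAP (cat.), CH2Cl2, rt
Reagents that add atoms: acetic anhydride, CC(=O)OC(C)=O
Why: DMAP-catalysed acetylation caps both secondary hydroxyls so that they cannot trap the oxocarbenium ion of step 14, and the ester at the benzylic C4 oxygen disfavours its ionisation.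

Step 13
Reactants: 20 (2R,3S,4S)-7,8-bis(benzyloxy)-2-[3,4-bis(benzyloxy)phenyl]-6-ethynylchromane-3,4-diyl diacetate
Product: 21 (Z)-2-{(2R,3S,4S)-3,4-diacetoxy-7,8-bis(benzyloxy)-2-[3,4-bis(benzyloxy)phenyl]chroman-6-yl}ethenyl benzoate
Conditions: PhCO2H, [RuCl2(p-cymene)]2 (2 mol%), P(4-ClC6H4)3 (6 mol%), DMAP (8 mol%), toluene, 60 °C
Reagents that add atoms: benzoic acid, O=C(O)c1ccccc1
Why: anti-Markovnikov hydro-acyloxylation of the terminal alkyne through the vinylidene complex formed from [RuCl2(p-cymene)]2 adds benzoic acid to the terminal carbon and should give the Z enol ester selectively.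

Step 14
Reactants: 21 (Z)-2-{(2R,3S,4S)-3,4-diacetoxy-7,8-bis(benzyloxy)-2-[3,4-bis(benzyloxy)phenyl]chroman-6-yl}ethenyl benzoate; 6 [2,3-bis(benzyloxy)phenoxy][3,4-bis(benzyloxy)phenyl]methyl pivalate
Product: 22 (2R,3R,4S)-7,8-bis(benzyloxy)-2-[3,4-bis(benzyloxy)phenyl]-4-{(2R,3S,4S)-3,4-diacetoxy-7,8-bis(benzyloxy)-2-[3,4-bis(benzyloxy)phenyl]chroman-6-yl}chroman-3-yl benzoate (upper ring all-cis)
Conditions: 6 (1.3 equiv), chiral imidodiphosphorimidate Brønsted acid of the appropriate handedness (IDPi, BINOL-derived, 5 mol%), 5 Å MS, toluene, −60 °C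
Reagents that add atoms: none
Why: Proposed new method: the chiral acid protonates the pivalate carbonyl of 6 and pivalic acid leaves (the aryloxy group cannot, since that would leave only an acyloxy-stabilised cation), so the O-aryl oxocarbenium ion, a cationic 2-oxadiene C4a=C8a–O1=C2, forms as a contact ion pair with the chiral anion; the benzoyloxy-bearing alkene carbon of 21 attacks C2 (C2–C3 bond), C4a of ring A captures the resulting C4 benzylic cation (C4–C4a bond) and loss of the proton returns the acid. The closest known reaction type is the Lewis-acid-promoted oxa-Povarov reaction of aryl oxocarbenium ions with styrenes, together with chiral-acid-catalysed Povarov reactions and counter-anion-directed additions to oxocarbenium ions; new are the β-acyloxystyrene partner and the chiral ion pair in this setting. The upper ring C closes in a formal inverse-electron-demand [4+2] mode, in stepwise terms an intermolecular Prins-type addition followed by a six-membered Friedel–Crafts closure that is 6-endo with respect to the C4a=C8a bond. C3 and C4 should be cis because the Z alkene adds suprafacially (a stepwise closure through the chair with both aryl groups equatorial gives the same 2,4-cis result), C2 and C3 should be cis because the alkene approaches the E-configured oxocarbenium ion endo, and the absolute sense at C2 is set by the chiral anion, the lower stereocentres being too remote to matter. The step needs regioselectivity (C2 to the oxygen-bearing alkene carbon), secured by the lower ring A, whose C7 oxygen (ortho) and O1 (para) stabilise the C4 cation far better than a benzoyloxy group would stabilise the alternative, and it needs site selectivity in ring A, secured because the only free position ortho to O1 is C4a, which is also para to the C7 oxygen. It also needs chemoselective ionisation of the acylal in the presence of the lower C4 acetate, secured by the far greater stabilisation of the oxocarbenium ion and the low temperature.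

Step 15
Reactants: 22 (2R,3R,4S)-7,8-bis(benzyloxy)-2-[3,4-bis(benzyloxy)phenyl]-4-{(2R,3S,4S)-3,4-diacetoxy-7,8-bis(benzyloxy)-2-[3,4-bis(benzyloxy)phenyl]chroman-6-yl}chroman-3-yl benzoate
Product: 23 (2R,3R,4S)-7,8-bis(benzyloxy)-2-[3,4-bis(benzyloxy)phenyl]-6-{(2R,3R,4S)-7,8-bis(benzyloxy)-2-[3,4-bis(benzyloxy)phenyl]-3-hydroxychroman-4-yl}chromane-3,4-diol
Conditions: K2CO3 (cat.), MeOH/THF, rt
Reagents that add atoms: none
Why: base-catalysed transesterification (Zemplén-type methanolysis) removes the benzoate and both acetates by attack at the acyl carbons, so no stereocentre is touched.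

Step 16
Reactants: 23 (2R,3R,4S)-7,8-bis(benzyloxy)-2-[3,4-bis(benzyloxy)phenyl]-6-{(2R,3R,4S)-7,8-bis(benzyloxy)-2-[3,4-bis(benzyloxy)phenyl]-3-hydroxychroman-4-yl}chromane-3,4-diol
Product: 24 (2R,3R,4S)-2-(3,4-dihydroxyphenyl)-6-[(2R,3R,4R)-2-(3,4-dihydroxyphenyl)-3,7,8-trihydroxychroman-4-yl]chromane-3,4,7,8-tetrol
Conditions: H2 (1 atm), Pd(OH)2/C, THF/H2O, rt
Reagents that add atoms: none
Why: hydrogenolysis of the eight aryl benzyl ethers over Pd(OH)2/C in a neutral, alcohol-free medium should free the phenols while the secondary benzylic C–O bonds (O1–C2 of both units and the lower C4 hydroxyl), which cleave much more slowly, are kept.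

**Compound list**

1 | 2,3-bis(benzyloxy)benzaldehyde | O=Cc1cccc(OCc2ccccc2)c1OCc1ccccc1 | starting material
2 | 2,3-bis(benzyloxy)phenyl formate (formed in the flask) | O=COc1cccc(OCc2ccccc2)c1OCc1ccccc1 | intermediate
3 | 2,3-bis(benzyloxy)phenol | Oc1cccc(OCc2ccccc2)c1OCc1ccccc1 | intermediate
4 | 3,4-bis(benzyloxy)benzaldehyde | O=Cc1ccc(OCc2ccccc2)c(OCc2ccccc2)c1 | starting material
5 | chloro[3,4-bis(benzyloxy)phenyl]methyl pivalate (racemic, formed in the flask) | CC(C)(C)C(=O)OC(Cl)c1ccc(OCc2ccccc2)c(OCc2ccccc2)c1 | intermediate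
6 | [2,3-bis(benzyloxy)phenoxy][3,4-bis(benzyloxy)phenyl]methyl pivalate (racemic at the acetal carbon) | CC(C)(C)C(=O)OC(Oc1cccc(OCc2ccccc2)c1OCc1ccccc1)c1ccc(OCc2ccccc2)c(OCc2ccccc2)c1 | intermediate
7 | 2,3,4-trihydroxybenzaldehyde | O=Cc1ccc(O)c(O)c1O | starting material
8 | 3,4-bis(benzyloxy)-2-hydroxybenzaldehyde | O=Cc1ccc(OCc2ccccc2)c(OCc2ccccc2)c1O | intermediate
9 | 3,4-bis(benzyloxy)-5-bromo-2-hydroxybenzaldehyde | O=Cc1cc(Br)c(OCc2ccccc2)c(OCc2ccccc2)c1O | intermediate
10 | 3,4-bis(benzyloxy)-5-bromo-2-(tert-butyldimethylsilyloxy)benzaldehyde | O=Cc1cc(Br)c(OCc2ccccc2)c(OCc2ccccc2)c1O[Si](C)(C)C(C)(C)C | intermediate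
11 | 1,2-bis(benzyloxy)-4-ethynylbenzene | C#Cc1ccc(OCc2ccccc2)c(OCc2ccccc2)c1 | intermediate
12 | methyl{[3,4-bis(benzyloxy)phenyl]ethynyl}zinc (formed in the flask) | C[Zn]C#Cc1ccc(OCc2ccccc2)c(OCc2ccccc2)c1 | intermediate
13 | (1R)-1-[3,4-bis(benzyloxy)-5-bromo-2-(tert-butyldimethylsilyloxy)phenyl]-3-[3,4-bis(benzyloxy)phenyl]prop-2-yn-1-ol | O[C@@H](c1cc(Br)c(OCc2ccccc2)c(OCc2ccccc2)c1O[Si](C)(C)C(C)(C)C)C#Cc1ccc(OCc2ccccc2)c(OCc2ccccc2)c1 | intermediate
14 | (1R,2Z)-1-[3,4-bis(benzyloxy)-5-bromo-2-(tert-butyldimethylsilyloxy)phenyl]-3-[3,4-bis(benzyloxy)phenyl]prop-2-en-1-ol | O[C@@H](c1cc(Br)c(OCc2ccccc2)c(OCc2ccccc2)c1O[Si](C)(C)C(C)(C)C)/C=C\c1ccc(OCc2ccccc2)c(OCc2ccccc2)c1 | intermediate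
15 | (S)-[3,4-bis(benzyloxy)-5-bromo-2-(tert-butyldimethylsilyloxy)phenyl]{(2R,3S)-3-[3,4-bis(benzyloxy)phenyl]oxiran-2-yl}methanol (cis-epoxide, threo to the carbinol) | O[C@@H](c1cc(Br)c(OCc2ccccc2)c(OCc2ccccc2)c1O[Si](C)(C)C(C)(C)C)[C@H]1O[C@H]1c1ccc(OCc2ccccc2)c(OCc2ccccc2)c1 | intermediate
16 | (S)-[3,4-bis(benzyloxy)-5-bromo-2-hydroxyphenyl]{(2R,3S)-3-[3,4-bis(benzyloxy)phenyl]oxiran-2-yl}methanol (formed in the flask) | O[C@@H](c1cc(Br)c(OCc2ccccc2)c(OCc2ccccc2)c1O)[C@H]1O[C@H]1c1ccc(OCc2ccccc2)c(OCc2ccccc2)c1 | intermediate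
17 | (2R,3R,4S)-7,8-bis(benzyloxy)-2-[3,4-bis(benzyloxy)phenyl]-6-bromochromane-3,4-diol (2,3-cis-3,4-trans) | Brc1cc2c(c(OCc3ccccc3)c1OCc1ccccc1)O[C@H](c1ccc(OCc3ccccc3)c(OCc3ccccc3)c1)[C@H](O)[C@H]2O | intermediate
18 | (2R,3R,4S)-7,8-bis(benzyloxy)-2-[3,4-bis(benzyloxy)phenyl]-6-[(trimethylsilyl)ethynyl]chromane-3,4-diol (formed in the flask) | C[Si](C)(C)C#Cc1cc2c(c(OCc3ccccc3)c1OCc1ccccc1)O[C@H](c1ccc(OCc3ccccc3)c(OCc3ccccc3)c1)[C@H](O)[C@H]2O | intermediate
19 | (2R,3R,4S)-7,8-bis(benzyloxy)-2-[3,4-bis(benzyloxy)phenyl]-6-ethynylchromane-3,4-diol | C#Cc1cc2c(c(OCc3ccccc3)c1OCc1ccccc1)O[C@H](c1ccc(OCc3ccccc3)c(OCc3ccccc3)c1)[C@H](O)[C@H]2O | intermediate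
20 | (2R,3S,4S)-7,8-bis(benzyloxy)-2-[3,4-bis(benzyloxy)phenyl]-6-ethynylchromane-3,4-diyl diacetate | C#Cc1cc2c(c(OCc3ccccc3)c1OCc1ccccc1)O[C@H](c1ccc(OCc3ccccc3)c(OCc3ccccc3)c1)[C@H](OC(C)=O)[C@H]2OC(C)=O | intermediate
21 | (Z)-2-{(2R,3S,4S)-3,4-diacetoxy-7,8-bis(benzyloxy)-2-[3,4-bis(benzyloxy)phenyl]chroman-6-yl}ethenyl benzoate | O=C(O/C=C\c1cc2c(c(OCc3ccccc3)c1OCc1ccccc1)O[C@H](c1ccc(OCc3ccccc3)c(OCc3ccccc3)c1)[C@H](OC(C)=O)[C@H]2OC(C)=O)c1ccccc1 | intermediate
22 | (2R,3R,4S)-7,8-bis(benzyloxy)-2-[3,4-bis(benzyloxy)phenyl]-4-{(2R,3S,4S)-3,4-diacetoxy-7,8-bis(benzyloxy)-2-[3,4-bis(benzyloxy)phenyl]chroman-6-yl}chroman-3-yl benzoate (upper ring 2,3-cis-3,4-cis; lower ring 2,3-cis-3,4-trans) | c1ccccc1COc1ccc([C@H]2Oc3c(ccc(OCc4ccccc4)c3OCc3ccccc3)[C@@H](c3cc4c(c(OCc5ccccc5)c3OCc3ccccc3)O[C@H](c3ccc(OCc5ccccc5)c(OCc5ccccc5)c3)[C@H](OC(C)=O)[C@H]4OC(C)=O)[C@H]2OC(=O)c2ccccc2)cc1OCc1ccccc1 | intermediate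
23 | (2R,3R,4S)-7,8-bis(benzyloxy)-2-[3,4-bis(benzyloxy)phenyl]-6-{(2R,3R,4S)-7,8-bis(benzyloxy)-2-[3,4-bis(benzyloxy)phenyl]-3-hydroxychroman-4-yl}chromane-3,4-diol | c1ccccc1COc1ccc([C@H]2Oc3c(ccc(OCc4ccccc4)c3OCc3ccccc3)[C@@H](c3cc4c(c(OCc5ccccc5)c3OCc3ccccc3)O[C@H](c3ccc(OCc5ccccc5)c(OCc5ccccc5)c3)[C@H](O)[C@H]4O)[C@H]2O)cc1OCc1ccccc1 | intermediate
24 | (2R,3R,4S)-2-(3,4-dihydroxyphenyl)-6-[(2R,3R,4R)-2-(3,4-dihydroxyphenyl)-3,7,8-trihydroxychroman-4-yl]chromane-3,4,7,8-tetrol | Oc1ccc([C@H]2Oc3c(ccc(O)c3O)[C@@H](c3cc4c(c(O)c3O)O[C@H](c3ccc(O)c(O)c3)[C@H](O)[C@H]4O)[C@H]2O)cc1O | target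

**Step count and risks**

Total step count: 16. Longest linear sequence: 13 steps (from 7 through steps 3, 4, 5 and 7 to 16).

Steps most likely to fail:

1. Step 14 (Proposed new method). What may go wrong: the chiral ion pair fails to discriminate the faces of C2, or a background pathway through the released pivalic acid competes. A long-lived C4 cation could also erode the cis relations, and Prins-type oligomerisation of the electron-rich enol ester could take over. Fallback: setting out from 21 and 6, the union is run under the conditions of the parent reaction, SnCl4 (1.1 equiv) in CH2Cl2 at −78 °C, giving up catalyst control and relying only on the endo preference. Because the lower unit is enantiopure, the two all-cis adducts are diastereomers: 22 and the isomer of 22 with the mirror-image upper ring F1. They are separated by preparative HPLC and the route is rejoined at 22.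

2. Step 10. What may go wrong: ionisation at the benzylic epoxide carbon before the phenol attacks (loss of the inversion at C2), 5-exo opening at C3 to a dihydrobenzofuran, or ionisation of the C4 carbinol under acid. Fallback: setting out from 15, the phenol 16 is freed with buffered fluoride as before, and the proton catalyst is replaced by Ti(Oi-Pr)4 (1.5 equiv, CH2Cl2, rt). The titanium binds the C4 alkoxide, the epoxide oxygen and the phenoxide and delivers the phenoxide to C-3 of the 2,3-epoxy alcohol (flavan C2) in an SN2 manner (titanium-mediated opening of 2,3-epoxy alcohols). The ring closure thus changes from electrophile activation by a proton to a templated nucleophilic substitution. The route is rejoined at 17; this fallback makes no new compound (F0).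

3. Step 16. What may go wrong: hydrogenolytic loss of the lower C4 hydroxyl, or its exchange through a para-quinone methide once the C7 phenol is free. Fallback: setting out from 23, the three carbinols are silylated (TESOTf, 2,6-lutidine, CH2Cl2, 0 °C) to the tris(triethylsilyl) ether of 23 F2. Hydrogenolysis (H2, Pd(OH)2/C, EtOAc) then gives the octaphenol with the three carbinols still silylated F3; a silyl ether at C4 neither ionises nor hydrogenolyses readily. Buffered fluoride (HF·pyridine, pyridine, THF, 0 °C) finally releases the carbinols and the route comes back at 24.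

**Further compounds**

F1 | step 14 | isomer of 22 with the enantiomeric upper ring (upper ring 2S,3S,4R and all-cis; lower unit unchanged) | c1ccccc1COc1ccc([C@@H]2Oc3c(ccc(OCc4ccccc4)c3OCc3ccccc3)[C@H](c3cc4c(c(OCc5ccccc5)c3OCc3ccccc3)O[C@H](c3ccc(OCc5ccccc5)c(OCc5ccccc5)c3)[C@H](OC(C)=O)[C@H]4OC(C)=O)[C@@H]2OC(=O)c2ccccc2)cc1OCc1ccccc1
F0 | step 10 | none | none
F2 | step 16 | tris(triethylsilyl) ether of 23 (upper 3-O, lower 3-O and lower 4-O silylated; configuration as in 23) | c1ccccc1COc1ccc([C@H]2Oc3c(ccc(OCc4ccccc4)c3OCc3ccccc3)[C@@H](c3cc4c(c(OCc5ccccc5)c3OCc3ccccc3)O[C@H](c3ccc(OCc5ccccc5)c(OCc5ccccc5)c3)[C@H](O[Si](CC)(CC)CC)[C@H]4O[Si](CC)(CC)CC)[C@H]2O[Si](CC)(CC)CC)cc1OCc1ccccc1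
F3 | step 16 | tris(triethylsilyl) ether of 24 (upper 3-O, lower 3-O and lower 4-O silylated, all eight phenols free; configuration as in 24) | Oc1ccc([C@H]2Oc3c(ccc(O)c3O)[C@@H](c3cc4c(c(O)c3O)O[C@H](c3ccc(O)c(O)c3)[C@H](O[Si](CC)(CC)CC)[C@H]4O[Si](CC)(CC)CC)[C@H]2O[Si](CC)(CC)CC)cc1O
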